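**Plan**

1. Numbering (terpenoid): ring A = C1–C5 + C10, ring B = C5–C10, C11 = benzylic CH2. Retrosynthetic cuts, in order: the oxazole C2 carbon (from an o-aminophenol, made from resorcinol 24 by azo coupling and reduction); the C8 methyl (from a C8 ketone via =CH2); the C5–C6 bond; then C8–vinyl, C9–C11, C9–CH3 and the two Diels–Alder bonds C3–C8 and C9–C10.
2. Enabling feature: the C3=C4 olefin of ring A is allylic to C5–C6 and C8 of ring B can be a carbonyl carbon, so C3=C4–C5–C6–C7–C8(=O) is the retron of an anionic oxy-Cope shift. Undoing it reconnects C3 to C8 and turns the cis-fused decalin into a 2-vinylbicyclo[2.2.2]oct-5-en-2-ol.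
3. Forward order of rings: the bicyclo[2.2.2]octene (its cyclohexene ring is the future ring A, bridged by C8–C9) by Diels–Alder reaction; the arene joined at C9 by enolate benzylation; ring B closed by the C5–C6 bond while the temporary C3–C8 bridge opens; the oxazole ring last.
4. Stereochemistry: absolute sense from the organocatalytic Diels–Alder reaction (bridgeheads = C3 and C10); C9 by alkylation on the olefin-bridge face; C5 (methyl cis to H-10) by the cage-controlled sigmatropic shift; C8 by hydrogenation from the alpha face.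
5. Helpers: the C8 alkoxide/ketone (activating group, converted into the C8 methyl in steps 12–13), the C3–C8 bond (temporary ring, opened in the key step) and two MOM ethers (removed in step 14).

Key step: step 11

Remark: 4-methoxybenzene-1,3-diol, 2-methylcyclohex-2-en-1-one, acrolein and both enantiomers of 5-benzyl-2,2,3-trimethylimidazolidin-4-one hydrochloride are taken to be commercial. "Alpha" means the face of ring B that carries H-10, the C5 methyl and C11; "beta" means the face of the C8 and C9 methyls.

**Route**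

Step 1
Reactants: 1 4-methoxybenzene-1,3-diol
Product: 2 1-methoxy-2,4-bis(methoxymethoxy)benzene
Conditions: MOMCl (2.5 equiv), i-Pr2NEt, CH2Cl2, 0 °C to rt
Reagents that add atoms: chloromethyl methyl ether, COCCl
Why: Acetal protection (O-alkylation) of both phenols gives base-stable MOM ethers that later direct ortho-lithiation and come off with mild acid; no stereocentre is formed.

Step 2
Reactants: 2 1-methoxy-2,4-bis(methoxymethoxy)benzene
Product: 4 [3-methoxy-2,6-bis(methoxymethoxy)phenyl]methanol, via aryllithium 3 (not isolated)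
Conditions: n-BuLi, TMEDA, THF, 0 °C; then paraformaldehyde, −78 °C to rt; aqueous work-up
Reagents that add atoms: formaldehyde (used as paraformaldehyde), C=O
Why: Directed ortho-metalation should occur at the ring position flanked by both OCH2OMe groups (the most acidic site), and the aryllithium is hydroxymethylated by formaldehyde; no stereocentre is formed.

Step 3
Reactants: 4 [3-methoxy-2,6-bis(methoxymethoxy)phenyl]methanol
Product: 5 2-(bromomethyl)-4-methoxy-1,3-bis(methoxymethoxy)benzene
Conditions: CBr4, PPh3, CH2Cl2, 0 °C; used at once in step 9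
Reagents that add atoms: tetrabromomethane, BrC(Br)(Br)Br
Why: The Appel reaction converts the benzylic alcohol into the bromide under neutral conditions that spare the acetal ethers; the electron-rich bromide is expected to be labile and is therefore not stored.

Step 4
Reactants: 6 2-methylcyclohex-2-en-1-one
Product: 8 6-methylcyclohexa-1,5-dien-1-yl trifluoromethanesulfonate, via lithium dienolate 7 (not isolated)
Conditions: LDA, THF, −78 °C; then PhNTf2, −78 to 0 °C
Reagents that add atoms: N-phenylbis(trifluoromethanesulfonimide), O=S(=O)(N(c1ccccc1)S(=O)(=O)C(F)(F)F)C(F)(F)F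
Why: Kinetic deprotonation of the enone at the alpha' carbon gives the cross-conjugated dienolate, which is O-sulfonylated (enol triflate formation); no stereocentre is formed.

Step 5
Reactants: 8 6-methylcyclohexa-1,5-dien-1-yl trifluoromethanesulfonate
Product: 9 2,3-dimethylcyclohexa-1,3-diene
Conditions: MeMgBr, Fe(acac)3 (5 mol %), THF/NMP, −30 to 0 °C; volatile product kept as a concentrated solution
Reagents that add atoms: methylmagnesium bromide, C[Mg]Br
Why: Iron-catalysed cross-coupling of an alkenyl triflate with a methyl Grignard reagent (Kumada-type coupling) replaces the triflate by methyl and keeps the diene; no stereocentre is formed.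

Step 6
Reactants: 9 2,3-dimethylcyclohexa-1,3-diene; 10 acrolein
Product: 11 (1R,2S,4S)-5,6-dimethylbicyclo[2.2.2]oct-5-ene-2-carbaldehyde (endo: CHO syn to the C5=C6 bridge)
Conditions: acrolein in excess (3 equiv); (5R)-5-benzyl-2,2,3-trimethylimidazolidin-4-one hydrochloride (10 mol %); MeCN/H2O 95:5; 0 °C to rt; the endo adduct is separated from the minor exo adduct by chromatography
Reagents that add atoms: none
Why: In this iminium-catalysed enantioselective Diels–Alder reaction (a [4+2] cycloaddition that keeps every atom of both partners) the benzyl group of the (E)-iminium ion is expected to block one face of acrolein and the endo transition state to place the formyl group on the side of the new olefin bridge, which together fix both bridgehead centres (the future C3 and C10), while the exo adduct is removed because it would lead to the enantiomeric ketone.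

Step 7
Reactants: 11 (1R,2S,4S)-5,6-dimethylbicyclo[2.2.2]oct-5-ene-2-carbaldehyde
Product: 13 (1S,4S)-5,6-dimethylbicyclo[2.2.2]oct-5-en-2-one, via piperidine enamine 12 (not isolated)
Conditions: piperidine, 4 Å molecular sieves, Et2O, rt; then CuCl (10 mol %), O2 (1 atm), MeCN, 0 °C to rt
Reagents that add atoms: dioxygen, O=O
Why: Copper-catalysed aerobic cleavage of the enamine C=C bond (deformylative oxygenation of an aldehyde enamine) should give the nor-ketone and N-formylpiperidine while the isolated tetrasubstituted olefin stays inert to triplet oxygen; the bridgehead centres are untouched and the C2 centre disappears.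

Step 8
Reactants: 13 (1S,4S)-5,6-dimethylbicyclo[2.2.2]oct-5-en-2-one
Product: 15 (1S,4S)-3,5,6-trimethylbicyclo[2.2.2]oct-5-en-2-one (both C3 epimers), via lithium enolate 14 (not isolated)
Conditions: LDA, THF, −78 °C; then MeI, −78 to 0 °C
Reagents that add atoms: iodomethane, CI
Why: Enolate alkylation at the only enolisable position (C3, since the bridgehead C1 cannot enolise) installs the methyl group, and the C3 configuration is of no consequence because this centre is made planar again in step 9.

Step 9
Reactants: 15 (1S,4S)-3,5,6-trimethylbicyclo[2.2.2]oct-5-en-2-one; 5 2-(bromomethyl)-4-methoxy-1,3-bis(methoxymethoxy)benzene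
Product: 17 (1S,3S,4R)-3-{[3-methoxy-2,6-bis(methoxymethoxy)phenyl]methyl}-3,5,6-trimethylbicyclo[2.2.2]oct-5-en-2-one (arylmethyl syn to the C5=C6 bridge), via lithium enolate 16 (not isolated)
Conditions: LDA, THF, −78 to 0 °C; then DMPU and 5, −78 °C to rt
Reagents that add atoms: none
Why: Alkylation of the tetrasubstituted enolate with the benzylic bromide creates the quaternary carbon (future C9), and the electrophile is expected to approach from the face of the olefin bridge, which is less hindered than the face under the inward-pointing hydrogens of the CH2–CH2 bridge, so that the arylmethyl group ends syn to the olefin bridge and the methyl group syn to the CH2–CH2 bridge.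

Step 10
Reactants: 17 (1S,3S,4R)-3-{[3-methoxy-2,6-bis(methoxymethoxy)phenyl]methyl}-3,5,6-trimethylbicyclo[2.2.2]oct-5-en-2-one
Product: 18 (1S,2S,3S,4R)-2-ethenyl-3-{[3-methoxy-2,6-bis(methoxymethoxy)phenyl]methyl}-3,5,6-trimethylbicyclo[2.2.2]oct-5-en-2-ol (vinyl syn to the C5=C6 bridge)
Conditions: vinylmagnesium bromide, anhydrous CeCl3, THF, −78 to 0 °C
Reagents that add atoms: vinylmagnesium bromide, C=C[Mg]Br
Why: Cerium-mediated Grignard 1,2-addition to the non-enolisable hindered ketone should occur from the olefin-bridge side of the carbonyl (the side free of the CH2–CH2 bridge hydrogens), which places the vinyl group syn to C5=C6 (and the hydroxyl syn to the CH2–CH2 bridge) as the rearrangement requires.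

Step 11
Reactants: 18 (1S,2S,3S,4R)-2-ethenyl-3-{[3-methoxy-2,6-bis(methoxymethoxy)phenyl]methyl}-3,5,6-trimethylbicyclo[2.2.2]oct-5-en-2-ol
Product: 21 (1S,4aR,8aR)-1-{[3-methoxy-2,6-bis(methoxymethoxy)phenyl]methyl}-1,4a,5-trimethyl-3,4,4a,7,8,8a-hexahydronaphthalen-2(1H)-one (cis-fused; terpenoid C8 ketone), via potassium alkoxide 19 (not isolated), via potassium enolate 20 (not isolated)
Conditions: KH, 18-crown-6, THF, 0 to 50 °C; then H2O, −78 °C to rt
Reagents that add atoms: none
Why: KH/18-crown-6 gives the free potassium alkoxide 19, whose C6=C7–C8(O−)–C3–C4=C5 hexa-1,5-diene unit should undergo a charge-accelerated [3,3]-sigmatropic shift that breaks the bridging C3–C8 bond, makes the C5–C6 bond and leaves the C3=C4 olefin and the C7=C8 enolate 20, which is protonated on quench. The closest known reaction type is the anionic oxy-Cope rearrangement of 2-vinylbicyclo[2.2.2]oct-5-en-2-ols to cis-fused octalones. Ring B (C5–C6–C7–C8–C9–C10) is closed in a concerted suprafacial six-centre array held in a boat geometry by the bicyclic cage, not by a stepwise exo or endo attack. The new quaternary centre C5 is controlled by the cage: C6 can only reach the face of C5 that looks at the C8–C9 bridge, so the C5–C6 and C10–C9 bonds end cis on ring A and the C5 methyl ends cis to H-10, while C9 and C10 pass through untouched. The step needs the vinyl group on the olefin side of C8 (set in step 10) and needs the sigmatropic path to outrun alkoxide fragmentation; the crown-separated alkoxide, the enforced proximity of C6 and C5 and the absence of enolisable hydrogens next to C8 are expected to secure this.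

Step 12
Reactants: 21 (1S,4aR,8aR)-1-{[3-methoxy-2,6-bis(methoxymethoxy)phenyl]methyl}-1,4a,5-trimethyl-3,4,4a,7,8,8a-hexahydronaphthalen-2(1H)-one
Product: 22 4-methoxy-1,3-bis(methoxymethoxy)-2-{[(1S,4aR,8aS)-1,4a,5-trimethyl-2-methylidene-1,2,3,4,4a,7,8,8a-octahydronaphthalen-1-yl]methyl}benzene
Conditions: Ph3PCH3Br, KOtBu, toluene, 90 °C
Reagents that add atoms: methyltriphenylphosphonium bromide, C[P+](c1ccccc1)(c1ccccc1)c1ccccc1.[Br-]
Why: Wittig methylenation at elevated temperature should convert the hindered C8 ketone next to the quaternary C9 into the exocyclic olefin; no stereocentre is formed and none of C5, C9 and C10 can epimerise.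

Step 13
Reactants: 22 4-methoxy-1,3-bis(methoxymethoxy)-2-{[(1S,4aR,8aS)-1,4a,5-trimethyl-2-methylidene-1,2,3,4,4a,7,8,8a-octahydronaphthalen-1-yl]methyl}benzene
Product: 23 4-methoxy-1,3-bis(methoxymethoxy)-2-{[(1R,2S,4aR,8aS)-1,2,4a,5-tetramethyl-1,2,3,4,4a,7,8,8a-octahydronaphthalen-1-yl]methyl}benzene
Conditions: H2 (4 atm), RhCl(PPh3)3 (10 mol %), benzene, rt
Reagents that add atoms: none
Why: Homogeneous catalytic hydrogenation should reduce the 1,1-disubstituted exocyclic olefin and leave the trisubstituted C3=C4 olefin, and hydrogen is expected to reach C8 from the alpha face (past H-10 only) because the beta face is blocked by the axial C9 methyl in the ring B chair that keeps C11 equatorial, so the C8 methyl ends beta (8S), cis to the C9 methyl.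

Step 14
Reactants: 23 4-methoxy-1,3-bis(methoxymethoxy)-2-{[(1R,2S,4aR,8aS)-1,2,4a,5-tetramethyl-1,2,3,4,4a,7,8,8a-octahydronaphthalen-1-yl]methyl}benzene
Product: 24 4-methoxy-2-{[(1R,2S,4aR,8aS)-1,2,4a,5-tetramethyl-1,2,3,4,4a,7,8,8a-octahydronaphthalen-1-yl]methyl}benzene-1,3-diol
Conditions: 3 M aq HCl, MeOH/THF, 45 °C
Reagents that add atoms: none
Why: Acid-catalysed acetal exchange with methanol removes both MOM ethers under conditions expected to be too mild to protonate the trisubstituted olefin; no stereocentre is touched.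

Step 15
Reactants: 24 4-methoxy-2-{[(1R,2S,4aR,8aS)-1,2,4a,5-tetramethyl-1,2,3,4,4a,7,8,8a-octahydronaphthalen-1-yl]methyl}benzene-1,3-diol
Product: 25 4-methoxy-6-[(E)-phenyldiazenyl]-2-{[(1R,2S,4aR,8aS)-1,2,4a,5-tetramethyl-1,2,3,4,4a,7,8,8a-octahydronaphthalen-1-yl]methyl}benzene-1,3-diol
Conditions: PhN2BF4, pyridine, THF, 0 °C
Reagents that add atoms: benzenediazonium tetrafluoroborate, N#[N+]c1ccccc1.F[B-](F)(F)F
Why: Azo coupling (electrophilic aromatic substitution) should occur at the only free ring position that is ortho to one hydroxyl and para to the other (the second free position is meta to both), and the diazonium ion does not attack the isolated olefin.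

Step 16
Reactants: 25 4-methoxy-6-[(E)-phenyldiazenyl]-2-{[(1R,2S,4aR,8aS)-1,2,4a,5-tetramethyl-1,2,3,4,4a,7,8,8a-octahydronaphthalen-1-yl]methyl}benzene-1,3-diol
Product: 27 5-methoxy-2-methyl-7-{[(1R,2S,4aR,8aS)-1,2,4a,5-tetramethyl-1,2,3,4,4a,7,8,8a-octahydronaphthalen-1-yl]methyl}-1,3-benzoxazol-6-ol, via aminoresorcinol 26 (not isolated)
Conditions: Na2S2O4, THF/H2O, 50 °C, argon; extraction with degassed solvent; then MeC(OEt)3 (excess), PPTS (10 mol %), toluene, 100 °C
Reagents that add atoms: triethyl orthoacetate, CCOC(C)(OCC)OCC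
Why: Dithionite cleaves the azo group reductively to the o-aminophenol, which condenses with the orthoester (imidate formation, then ring closure with loss of ethanol) to the 2-methylbenzoxazole, and only the hydroxyl next to the amino group can close the ring, so the other hydroxyl stays free.

**Compound list**

1 | 4-methoxybenzene-1,3-diol | COc1ccc(O)cc1O | starting material
2 | 1-methoxy-2,4-bis(methoxymethoxy)benzene | COCOc1ccc(OC)c(OCOC)c1 | intermediate
3 | [3-methoxy-2,6-bis(methoxymethoxy)phenyl]lithium | COCOc1ccc(OC)c(OCOC)c1[Li] | intermediate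
4 | [3-methoxy-2,6-bis(methoxymethoxy)phenyl]methanol | COCOc1ccc(OC)c(OCOC)c1CO | intermediate
5 | 2-(bromomethyl)-4-methoxy-1,3-bis(methoxymethoxy)benzene | COCOc1ccc(OC)c(OCOC)c1CBr | intermediate
6 | 2-methylcyclohex-2-en-1-one | CC1=CCCCC1=O | starting material
7 | lithium 6-methylcyclohexa-1,5-dien-1-olate | [Li+].[O-]C1=CCCC=C1C | intermediate
8 | 6-methylcyclohexa-1,5-dien-1-yl trifluoromethanesulfonate | CC1=CCCC=C1OS(=O)(=O)C(F)(F)F | intermediate
9 | 2,3-dimethylcyclohexa-1,3-diene | CC1=CCCC=C1C | intermediate
10 | acrolein (prop-2-enal) | C=CC=O | starting material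
11 | (1R,2S,4S)-5,6-dimethylbicyclo[2.2.2]oct-5-ene-2-carbaldehyde (endo) | O=C[C@H]1C[C@@H]2CC[C@H]1C(C)=C2C | intermediate
12 | 1-{[(1S,4S)-5,6-dimethylbicyclo[2.2.2]oct-5-en-2-ylidene]methyl}piperidine (piperidine enamine of 11; E/Z mixture) | C(=C1C[C@@H]2CC[C@H]1C(C)=C2C)N1CCCCC1 | intermediate
13 | (1S,4S)-5,6-dimethylbicyclo[2.2.2]oct-5-en-2-one | O=C1C[C@@H]2CC[C@H]1C(C)=C2C | intermediate
14 | lithium enolate of 13 | [Li+].[O-]C1=C[C@@H]2CC[C@H]1C(C)=C2C | intermediate
15 | (1S,4S)-3,5,6-trimethylbicyclo[2.2.2]oct-5-en-2-one (both C3 epimers) | O=C1C(C)[C@@H]2CC[C@H]1C(C)=C2C | intermediate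
16 | lithium enolate of 15 | [Li+].[O-]C1=C(C)[C@@H]2CC[C@H]1C(C)=C2C | intermediate
17 | (1S,3S,4R)-3-{[3-methoxy-2,6-bis(methoxymethoxy)phenyl]methyl}-3,5,6-trimethylbicyclo[2.2.2]oct-5-en-2-one | O=C1[C@@](C)(Cc3c(OCOC)c(OC)ccc3OCOC)[C@@H]2CC[C@H]1C(C)=C2C | intermediate
18 | (1S,2S,3S,4R)-2-ethenyl-3-{[3-methoxy-2,6-bis(methoxymethoxy)phenyl]methyl}-3,5,6-trimethylbicyclo[2.2.2]oct-5-en-2-ol | C=C[C@@]1(O)[C@@](C)(Cc3c(OCOC)c(OC)ccc3OCOC)[C@@H]2CC[C@H]1C(C)=C2C | intermediate
19 | potassium alkoxide of 18 | [K+].C=C[C@@]1([O-])[C@@](C)(Cc3c(OCOC)c(OC)ccc3OCOC)[C@@H]2CC[C@H]1C(C)=C2C | intermediate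
20 | potassium enolate of 21 (C7=C8 enolate) | [K+].COCOc1ccc(OC)c(OCOC)c1C[C@]1(C)C([O-])=CC[C@@]2(C)C(C)=CCC[C@@H]12 | intermediate
21 | (1S,4aR,8aR)-1-{[3-methoxy-2,6-bis(methoxymethoxy)phenyl]methyl}-1,4a,5-trimethyl-3,4,4a,7,8,8a-hexahydronaphthalen-2(1H)-one | COCOc1ccc(OC)c(OCOC)c1C[C@]1(C)C(=O)CC[C@@]2(C)C(C)=CCC[C@@H]12 | intermediate
22 | 4-methoxy-1,3-bis(methoxymethoxy)-2-{[(1S,4aR,8aS)-1,4a,5-trimethyl-2-methylidene-1,2,3,4,4a,7,8,8a-octahydronaphthalen-1-yl]methyl}benzene | COCOc1ccc(OC)c(OCOC)c1C[C@]1(C)C(=C)CC[C@@]2(C)C(C)=CCC[C@@H]12 | intermediate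
23 | 4-methoxy-1,3-bis(methoxymethoxy)-2-{[(1R,2S,4aR,8aS)-1,2,4a,5-tetramethyl-1,2,3,4,4a,7,8,8a-octahydronaphthalen-1-yl]methyl}benzene | COCOc1ccc(OC)c(OCOC)c1C[C@]1(C)[C@@H](C)CC[C@@]2(C)C(C)=CCC[C@@H]12 | intermediate
24 | 4-methoxy-2-{[(1R,2S,4aR,8aS)-1,2,4a,5-tetramethyl-1,2,3,4,4a,7,8,8a-octahydronaphthalen-1-yl]methyl}benzene-1,3-diol | COc1ccc(O)c(C[C@]2(C)[C@@H](C)CC[C@@]3(C)C(C)=CCC[C@@H]23)c1O | intermediate
25 | 4-methoxy-6-[(E)-phenyldiazenyl]-2-{[(1R,2S,4aR,8aS)-1,2,4a,5-tetramethyl-1,2,3,4,4a,7,8,8a-octahydronaphthalen-1-yl]methyl}benzene-1,3-diol | COc1cc(/N=N/c2ccccc2)c(O)c(C[C@]2(C)[C@@H](C)CC[C@@]3(C)C(C)=CCC[C@@H]23)c1O | intermediate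
26 | 4-amino-6-methoxy-2-{[(1R,2S,4aR,8aS)-1,2,4a,5-tetramethyl-1,2,3,4,4a,7,8,8a-octahydronaphthalen-1-yl]methyl}benzene-1,3-diol | COc1cc(N)c(O)c(C[C@]2(C)[C@@H](C)CC[C@@]3(C)C(C)=CCC[C@@H]23)c1O | intermediate
27 | 5-methoxy-2-methyl-7-{[(1R,2S,4aR,8aS)-1,2,4a,5-tetramethyl-1,2,3,4,4a,7,8,8a-octahydronaphthalen-1-yl]methyl}-1,3-benzoxazol-6-ol | COc1cc2nc(C)oc2c(C[C@]2(C)[C@@H](C)CC[C@@]3(C)C(C)=CCC[C@@H]23)c1O | target

**Summary**

Total step count: 16. Longest linear sequence: 13 steps (6 to 27, steps 4–16); the arene branch (steps 1–3) joins at step 9.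

Steps most likely to fail:

- Step 10. The 1,2-addition may lose facial control, or not take place at all, because the carbonyl sits between a bridgehead and the new quaternary carbon whose arylmethyl group lies on the face that must be attacked. Fallback, from 17 back to 18: 17 would be treated with ethynylmagnesium bromide and CeCl3 (THF, −78 to 0 °C) to give the ethynyl carbinol F1. This rod-shaped nucleophile is the least sensitive to the C9 substituents and should be steered by the cage alone. F1 would then be semi-hydrogenated (H2, 1 atm, Pd on CaCO3 poisoned with Pb(OAc)2, quinoline, EtOAc) to 18.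
- Step 13. Hydrogen may be delivered to both faces of the exocyclic olefin if the ring B conformers interconvert, and the catalyst may move the double bond into the ring. Fallback, from 22 back to 23: hydroboration of 22 with the bulky 9-BBN (THF, 60 °C), which touches only the 1,1-disubstituted olefin and amplifies the steric bias, then NaOH/H2O2, would give the primary alcohol F2. Tosylation (TsCl, pyridine) would give the tosylate F3, and LiEt3BH in THF would reduce it to the methyl compound 23.
- Step 16. The electron-rich aminoresorcinol may be oxidised by air before the orthoester closes the ring, and the aniline co-product competes for the orthoester. Fallback, from 23 to 27 (replaces steps 14–16): ortho-lithiation of 23 next to the OMOM group remote from the methoxy group (n-BuLi, TMEDA, THF, −20 °C) and quenching with I2 would give the aryl iodide F4. Goldberg amidation (acetamide, CuI, N,N'-dimethylethane-1,2-diamine, K3PO4, dioxane, 100 °C) would give the air-stable acetanilide F5. Aqueous HCl in MeOH would remove the MOM groups to give the dihydroxy acetanilide F6, and Mitsunobu-type cyclodehydration (PPh3, DIAD, THF) would close the oxazole to 27 without a free aminophenol ever being handled.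

**Further compounds**

F1 | step 10 | 2-ethynyl analogue of 18 (ethynyl syn to the C5=C6 bridge) | C#C[C@@]1(O)[C@@](C)(Cc3c(OCOC)c(OC)ccc3OCOC)[C@@H]2CC[C@H]1C(C)=C2C
F2 | step 13 | 8-beta-hydroxymethyl analogue of 23 (CH2OH in place of the C8 methyl) | COCOc1ccc(OC)c(OCOC)c1C[C@]1(C)[C@@H](CO)CC[C@@]2(C)C(C)=CCC[C@@H]12
F3 | step 13 | p-toluenesulfonate of F2 | COCOc1ccc(OC)c(OCOC)c1C[C@]1(C)[C@@H](COS(=O)(=O)c3ccc(C)cc3)CC[C@@]2(C)C(C)=CCC[C@@H]12
F4 | step 16 | aryl iodide of 23 (iodine ortho to the OMOM group remote from OMe) | COCOc1c(I)cc(OC)c(OCOC)c1C[C@]1(C)[C@@H](C)CC[C@@]2(C)C(C)=CCC[C@@H]12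
F5 | step 16 | N-aryl acetamide from F4 (NHAc in place of iodine) | COCOc1c(NC(C)=O)cc(OC)c(OCOC)c1C[C@]1(C)[C@@H](C)CC[C@@]2(C)C(C)=CCC[C@@H]12
F6 | step 16 | N-acetyl derivative of 26 (both phenols free) | CC(=O)Nc1cc(OC)c(O)c(C[C@]2(C)[C@@H](C)CC[C@@]3(C)C(C)=CCC[C@@H]23)c1O
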